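The flavone is disconnected at C3 of ring C, the only CH of the pyranone, which lies between C2 (bonded to O1 and ring B) and the C4 carbonyl. Removing that carbon leaves a 2-aryl-3-silyloxybenzofuran, so the plan is a single-carbon ring expansion: dibromocarbene adds to the furan enol ether bond and the cyclopropane opens to the 3-bromoflavone, making the C2–C3 and C3–C4 bonds and ring C at once. The precursor is a 7-benzyloxy-5,6-dimethoxybenzofuran carrying the benzyl-protected ring B at C2 and a TBS ether at C3, assembled by an anionic ester cyclisation; one hydrogenolysis then removes bromine and both benzyl groups.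

Key step: step 10

Remark: the ring A pattern (O1, 8-OBn, 7-OMe, 6-OMe, 5-H) is reached from 2-hydroxy-3,4-dimethoxybenzaldehyde only if its formyl carbon is excised (Dakin-type oxidation) and a new carbon is installed ortho to the phenol so formed; the target has no stereocentre, and the transient stereocentres of the cyclopropane intermediate and of fallback compounds are racemic.

Step 1
Reactants: 1 2-hydroxy-3,4-dimethoxybenzaldehyde
Product: 2 2-(benzyloxy)-3,4-dimethoxybenzaldehyde
Conditions: BnBr, K2CO3, DMF, 60 °C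
Reagents that add atoms: benzyl bromide, BrCc1ccccc1
Why: Williamson etherification of the acidic, hydrogen-bonded ortho-phenol with a reactive benzylic bromide installs the benzyl group on the oxygen that ends as the C8 hydroxyl, and nothing else in 1 is alkylated under carbonate conditions.

Step 2
Reactants: 2 2-(benzyloxy)-3,4-dimethoxybenzaldehyde
Product: 4 2-(benzyloxy)-3,4-dimethoxyphenol, via aryl formate 3 (not isolated)
Conditions: mCPBA, CH2Cl2, 0 °C to rt; aq. NaHCO3 wash; then K2CO3 (cat.), MeOH, rt
Reagents that add atoms: 3-chloroperoxybenzoic acid (mCPBA), OOC(=O)c1cccc(Cl)c1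
Why: Baeyer–Villiger (Dakin-type) oxidation of a benzaldehyde flanked by ortho and para alkoxy donors migrates the electron-rich aryl group to give the formate, whose mild methanolysis unveils the phenol oxygen that becomes O1 while the benzyl and methyl ethers are untouched.

Step 3
Reactants: 4 2-(benzyloxy)-3,4-dimethoxyphenol
Product: 5 3-(benzyloxy)-2-hydroxy-4,5-dimethoxybenzaldehyde
Conditions: MgCl2, Et3N, (CH2O)n, MeCN, reflux; aq. HCl work-up
Reagents that add atoms: paraformaldehyde (formaldehyde), C=O
Why: Magnesium-phenoxide-directed ortho-formylation delivers formaldehyde only to C6, the single free position ortho to the hydroxyl, a second equivalent of formaldehyde accepting hydride to give the salicylaldehyde whose formyl carbon becomes C4 of the flavone.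

Step 4
Reactants: 6 3-hydroxy-4,5-dimethoxybenzaldehyde
Product: 7 3-(benzyloxy)-4,5-dimethoxybenzaldehyde
Conditions: BnBr, K2CO3, DMF, 60 °C
Reagents that add atoms: benzyl bromide, BrCc1ccccc1
Why: Williamson etherification of the only phenol of 6 proceeds without competition and protects the future 3′-hydroxyl as a benzyl ether that is removable at the end together with the other one.

Step 5
Reactants: 7 3-(benzyloxy)-4,5-dimethoxybenzaldehyde
Product: 8 [3-(benzyloxy)-4,5-dimethoxyphenyl]methanol
Conditions: NaBH4, MeOH–THF, 0 °C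
Reagents that add atoms: none
Why: Borohydride reduction of the aromatic aldehyde to the benzylic alcohol is chemoselective because the molecule holds no other reducible group.

Step 6
Reactants: 8 [3-(benzyloxy)-4,5-dimethoxyphenyl]methanol
Product: 9 1-(benzyloxy)-5-(bromomethyl)-2,3-dimethoxybenzene
Conditions: PBr3, CH2Cl2, 0 °C
Reagents that add atoms: phosphorus tribromide, BrP(Br)Br
Why: Bromination of the primary benzylic alcohol with PBr3 (SN2 displacement on the phosphite ester) is fast at 0 °C and leaves aryl benzyl and methyl ethers intact.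

Step 7
Reactants: 5 3-(benzyloxy)-2-hydroxy-4,5-dimethoxybenzaldehyde; 9 1-(benzyloxy)-5-(bromomethyl)-2,3-dimethoxybenzene
Product: 10 3-(benzyloxy)-2-{[3-(benzyloxy)-4,5-dimethoxyphenyl]methoxy}-4,5-dimethoxybenzaldehyde
Conditions: K2CO3, DMF, rt to 50 °C
Reagents that add atoms: none
Why: Williamson O-alkylation (SN2) of the salicylaldehyde phenoxide by the benzylic bromide joins rings A and B through the future O1–C2 linkage and, by capping the electron-rich phenol, shields it from the oxidant of the next step.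

Step 8
Reactants: 10 3-(benzyloxy)-2-{[3-(benzyloxy)-4,5-dimethoxyphenyl]methoxy}-4,5-dimethoxybenzaldehyde
Product: 11 methyl 3-(benzyloxy)-2-{[3-(benzyloxy)-4,5-dimethoxyphenyl]methoxy}-4,5-dimethoxybenzoate
Conditions: I2, KOH, MeOH–THF, 0 °C
Reagents that add atoms: methanol, CO
Why: Oxidative esterification of the aromatic aldehyde with iodine and KOH in methanol gives the methyl ester in one operation, and the aryl methyl, aryl benzyl and benzylic ethers are inert to these conditions.

Step 9
Reactants: 11 methyl 3-(benzyloxy)-2-{[3-(benzyloxy)-4,5-dimethoxyphenyl]methoxy}-4,5-dimethoxybenzoate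
Product: 13 7-(benzyloxy)-2-[3-(benzyloxy)-4,5-dimethoxyphenyl]-3-[(tert-butyldimethylsilyl)oxy]-5,6-dimethoxy-1-benzofuran, via lithium benzofuranolate 12 (not isolated)
Conditions: LiN(iPr)2 (LDA, 2.5 equiv), THF, −78 to 0 °C; then TBSCl, DMPU, 0 °C to rt
Reagents that add atoms: tert-butyldimethylsilyl chloride, CC(C)(C)[Si](C)(C)Cl
Why: Intramolecular Claisen-type (Dieckmann-like) acylation, the oxygen counterpart of the base-mediated closure of 2-(benzylthio)benzoates and 2-(benzyloxy)benzonitriles, should follow ester-directed deprotonation of the ArCH2O group and a 5-exo-trig attack on the ester, after which the second equivalent of base gives the aromatic enolate that is O-silylated in the same flask, so that the oxidation-prone 2-arylbenzofuran-3(2H)-one is never handled.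

Step 10
Reactants: 13 7-(benzyloxy)-2-[3-(benzyloxy)-4,5-dimethoxyphenyl]-3-[(tert-butyldimethylsilyl)oxy]-5,6-dimethoxy-1-benzofuran; 14 bromoform
Product: 17 8-(benzyloxy)-2-[3-(benzyloxy)-4,5-dimethoxyphenyl]-3-bromo-6,7-dimethoxy-4H-chromen-4-one, via dibromocyclopropane adduct 15 (not isolated), via silyloxychromenylium bromide 16 (not isolated)
Conditions: CHBr3, KOtBu, toluene, −20 °C to rt; aq. HCl work-up
Reagents that add atoms: bromoform (14), BrC(Br)Br
Why: Proposed new method: dibromocarbene, released from bromoform by α-elimination with KOtBu, should add as an electrophile in a concerted [2+1] manner to the C2=C3 bond of 13, the only π bond carrying two oxygen donors, to give the cis-fused dibromocyclopropane 15. Ionisation of the bromide syn to the five-membered ring with disrotatory two-electron electrocyclic opening of the former C2–C3 σ bond, pushed by the lone pairs of O1 and of the silyloxy oxygen, should give the aromatic 3-bromo-4-silyloxychromenylium bromide 16, which loses the silyl group to bromide or tert-butoxide (any C2 tert-butoxide adduct reverting on the acidic work-up) to leave the carbonyl of 17. The closest known reaction types are the dihalocarbene ring expansion of cyclic silyl enol ethers to 2-halo-enones and the Ciamician–Dennstedt conversion of indoles into 3-haloquinolines, whereas a 3-silyloxybenzofuran has not been used in this way. Ring C is therefore formed not by cyclisation of a chain but by cheletropic cyclopropanation followed by electrocyclic enlargement of the furan ring, which creates the C2–C3 and C3–C4 bonds of the flavone in one operation. No stereocentre persists, since the two transient ones of 15 are cis by ring constraint and are destroyed on opening. The step needs chemoselectivity for the enol ether bond over the alkoxyarene rings and the benzylic C–H bonds, which the far higher nucleophilicity of a doubly oxygenated alkene should secure, and it needs the silyl ether to outlast tert-butoxide until the carbene has added, for which the bulk of the TBS group at low temperature is relied upon.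

Step 11
Reactants: 17 8-(benzyloxy)-2-[3-(benzyloxy)-4,5-dimethoxyphenyl]-3-bromo-6,7-dimethoxy-4H-chromen-4-one
Product: 18 8-hydroxy-2-(3-hydroxy-4,5-dimethoxyphenyl)-6,7-dimethoxy-4H-chromen-4-one (CNP0264497.0)
Conditions: H2 (1 atm), 10% Pd/C, Et3N, THF–MeOH, rt
Reagents that add atoms: none
Why: Heterogeneous palladium-catalysed hydrogenolysis cleaves both aryl benzyl ethers and the vinylic C3–Br bond, Et3N taking up the HBr, while the flavone C2=C3 bond, part of a conjugated pyranone, and the methyl ethers are not affected at 1 atm and rt.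

Compound list
1 | 2-hydroxy-3,4-dimethoxybenzaldehyde | COc1ccc(C=O)c(O)c1OC | starting material
2 | 2-(benzyloxy)-3,4-dimethoxybenzaldehyde | COc1ccc(C=O)c(OCc2ccccc2)c1OC | intermediate
3 | 2-(benzyloxy)-3,4-dimethoxyphenyl formate | COc1ccc(OC=O)c(OCc2ccccc2)c1OC | intermediate (not isolated)
4 | 2-(benzyloxy)-3,4-dimethoxyphenol | COc1ccc(O)c(OCc2ccccc2)c1OC | intermediate
5 | 3-(benzyloxy)-2-hydroxy-4,5-dimethoxybenzaldehyde | COc1cc(C=O)c(O)c(OCc2ccccc2)c1OC | intermediate
6 | 3-hydroxy-4,5-dimethoxybenzaldehyde | COc1cc(C=O)cc(O)c1OC | starting material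
7 | 3-(benzyloxy)-4,5-dimethoxybenzaldehyde | COc1cc(C=O)cc(OCc2ccccc2)c1OC | intermediate
8 | [3-(benzyloxy)-4,5-dimethoxyphenyl]methanol | COc1cc(CO)cc(OCc2ccccc2)c1OC | intermediate
9 | 1-(benzyloxy)-5-(bromomethyl)-2,3-dimethoxybenzene | COc1cc(CBr)cc(OCc2ccccc2)c1OC | intermediate
10 | 3-(benzyloxy)-2-{[3-(benzyloxy)-4,5-dimethoxyphenyl]methoxy}-4,5-dimethoxybenzaldehyde | COc1cc(C=O)c(OCc2cc(OC)c(OC)c(OCc3ccccc3)c2)c(OCc2ccccc2)c1OC | intermediate
11 | methyl 3-(benzyloxy)-2-{[3-(benzyloxy)-4,5-dimethoxyphenyl]methoxy}-4,5-dimethoxybenzoate | COC(=O)c1cc(OC)c(OC)c(OCc2ccccc2)c1OCc1cc(OC)c(OC)c(OCc2ccccc2)c1 | intermediate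
12 | lithium 7-(benzyloxy)-2-[3-(benzyloxy)-4,5-dimethoxyphenyl]-5,6-dimethoxy-1-benzofuran-3-olate | COc1cc(-c2oc3c(OCc4ccccc4)c(OC)c(OC)cc3c2[O-])cc(OCc2ccccc2)c1OC.[Li+] | intermediate (not isolated)
13 | 7-(benzyloxy)-2-[3-(benzyloxy)-4,5-dimethoxyphenyl]-3-[(tert-butyldimethylsilyl)oxy]-5,6-dimethoxy-1-benzofuran | COc1cc(-c2oc3c(OCc4ccccc4)c(OC)c(OC)cc3c2O[Si](C)(C)C(C)(C)C)cc(OCc2ccccc2)c1OC | intermediate
14 | bromoform | BrC(Br)Br | starting material
15 | 3-(benzyloxy)-1a-[3-(benzyloxy)-4,5-dimethoxyphenyl]-1,1-dibromo-6b-[(tert-butyldimethylsilyl)oxy]-4,5-dimethoxy-1a,6b-dihydro-1H-cyclopropa[b][1]benzofuran, racemic, cis-fused (one enantiomer drawn) | COc1cc([C@@]23Oc4c(OCc5ccccc5)c(OC)c(OC)cc4[C@]2(O[Si](C)(C)C(C)(C)C)C3(Br)Br)cc(OCc2ccccc2)c1OC | intermediate (not isolated)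
16 | 8-(benzyloxy)-2-[3-(benzyloxy)-4,5-dimethoxyphenyl]-3-bromo-4-[(tert-butyldimethylsilyl)oxy]-6,7-dimethoxychromenylium bromide | COc1cc(-c2[o+]c3c(OCc4ccccc4)c(OC)c(OC)cc3c(O[Si](C)(C)C(C)(C)C)c2Br)cc(OCc2ccccc2)c1OC.[Br-] | intermediate (not isolated)
17 | 8-(benzyloxy)-2-[3-(benzyloxy)-4,5-dimethoxyphenyl]-3-bromo-6,7-dimethoxy-4H-chromen-4-one | COc1cc(-c2oc3c(OCc4ccccc4)c(OC)c(OC)cc3c(=O)c2Br)cc(OCc2ccccc2)c1OC | intermediate
18 | 8-hydroxy-2-(3-hydroxy-4,5-dimethoxyphenyl)-6,7-dimethoxy-4H-chromen-4-one | COc1cc(-c2cc(=O)c3cc(OC)c(OC)c(O)c3o2)cc(O)c1OC | target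

Total step count: 11
Longest linear sequence: 8 steps (steps 1–3 and 7–11 from 1; equally steps 4–11 from 6)

Steps most likely to fail

Step 10. tert-Butoxide may strip the silyl group before the carbene arrives, or addition to the crowded tetrasubstituted enol ether may be slower than carbene decay, so that no ring enlargement takes place. The fallback is the classical chalcone route; it sets out from 5 and 7 and comes back to the route at 18. Addition of MeMgBr (excess, THF, 0 °C) to 5 should give racemic 1-[3-(benzyloxy)-2-hydroxy-4,5-dimethoxyphenyl]ethan-1-ol F1, which MnO2 in CH2Cl2 should oxidise to 1-[3-(benzyloxy)-2-hydroxy-4,5-dimethoxyphenyl]ethan-1-one F2. Claisen–Schmidt condensation of F2 with 7 (KOH, EtOH, rt) should give (2E)-1-[3-(benzyloxy)-2-hydroxy-4,5-dimethoxyphenyl]-3-[3-(benzyloxy)-4,5-dimethoxyphenyl]prop-2-en-1-one F3. Oxidative cyclisation with catalytic I2 in DMSO at 120 °C should then give 8-(benzyloxy)-2-[3-(benzyloxy)-4,5-dimethoxyphenyl]-6,7-dimethoxy-4H-chromen-4-one F4, and hydrogenolysis as in step 11, without the amine, should give 18.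

Step 9. The amide base may fail to remove the weakly acidic benzylic proton next to the electron-rich ring B, or may metalate C6–H of ring A so that the ester is lost to intermolecular condensation; a [1,2]-Wittig shift of the benzylic anion is a further drain. The fallback forms the O1–C2 bond last by intramolecular O-alkylation; it sets out from 5 and 9 and comes back at 13. The Grignard reagent made from 9 (Mg, THF, 0 °C, slow addition) is added to 5, previously converted into its magnesium phenoxide with iPrMgCl, to give racemic 1-[3-(benzyloxy)-2-hydroxy-4,5-dimethoxyphenyl]-2-[3-(benzyloxy)-4,5-dimethoxyphenyl]ethan-1-ol F5. MnO2 in CH2Cl2 should give the deoxybenzoin 1-[3-(benzyloxy)-2-hydroxy-4,5-dimethoxyphenyl]-2-[3-(benzyloxy)-4,5-dimethoxyphenyl]ethan-1-one F6, and CuBr2 in EtOAc–CHCl3 at reflux should give racemic 2-bromo-1-[3-(benzyloxy)-2-hydroxy-4,5-dimethoxyphenyl]-2-[3-(benzyloxy)-4,5-dimethoxyphenyl]ethan-1-one F7. K2CO3 in acetone under argon should close the ring to racemic 7-(benzyloxy)-2-[3-(benzyloxy)-4,5-dimethoxyphenyl]-5,6-dimethoxy-1-benzofuran-3(2H)-one F8, and TBSOTf with Et3N in CH2Cl2 at 0 °C should give 13.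

Step 3. Chelation of magnesium between the phenoxide and the neighbouring benzyloxy oxygen may slow formaldehyde transfer, so that conversion stalls or methoxymethylated by-products build up. The fallback introduces the carbon through an aryl bromide; it sets out from 4, uses 9 and comes back at 10. Ortho-bromination of 4 with NBS (CH2Cl2, catalytic iPr2NH, −40 °C), directed by the free hydroxyl to C6, should give 2-(benzyloxy)-6-bromo-3,4-dimethoxyphenol F9. Alkylation with 9 (K2CO3, DMF) should give 3-(benzyloxy)-1-bromo-2-{[3-(benzyloxy)-4,5-dimethoxyphenyl]methoxy}-4,5-dimethoxybenzene F10, and bromine–lithium exchange with nBuLi in THF at −78 °C followed by DMF should give 10, from which step 8 continues.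

Further compounds
F1 | step 10 | 1-[3-(benzyloxy)-2-hydroxy-4,5-dimethoxyphenyl]ethan-1-ol (racemic) | COc1cc(C(C)O)c(O)c(OCc2ccccc2)c1OC
F2 | step 10 | 1-[3-(benzyloxy)-2-hydroxy-4,5-dimethoxyphenyl]ethan-1-one | COc1cc(C(C)=O)c(O)c(OCc2ccccc2)c1OC
F3 | step 10 | (2E)-1-[3-(benzyloxy)-2-hydroxy-4,5-dimethoxyphenyl]-3-[3-(benzyloxy)-4,5-dimethoxyphenyl]prop-2-en-1-one | COc1cc(C(=O)/C=C/c2cc(OC)c(OC)c(OCc3ccccc3)c2)c(O)c(OCc2ccccc2)c1OC
F4 | step 10 | 8-(benzyloxy)-2-[3-(benzyloxy)-4,5-dimethoxyphenyl]-6,7-dimethoxy-4H-chromen-4-one | COc1cc(-c2cc(=O)c3cc(OC)c(OC)c(OCc4ccccc4)c3o2)cc(OCc2ccccc2)c1OC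
F5 | step 9 | 1-[3-(benzyloxy)-2-hydroxy-4,5-dimethoxyphenyl]-2-[3-(benzyloxy)-4,5-dimethoxyphenyl]ethan-1-ol (racemic) | COc1cc(C(O)Cc2cc(OC)c(OC)c(OCc3ccccc3)c2)c(O)c(OCc2ccccc2)c1OC
F6 | step 9 | 1-[3-(benzyloxy)-2-hydroxy-4,5-dimethoxyphenyl]-2-[3-(benzyloxy)-4,5-dimethoxyphenyl]ethan-1-one | COc1cc(C(=O)Cc2cc(OC)c(OC)c(OCc3ccccc3)c2)c(O)c(OCc2ccccc2)c1OC
F7 | step 9 | 2-bromo-1-[3-(benzyloxy)-2-hydroxy-4,5-dimethoxyphenyl]-2-[3-(benzyloxy)-4,5-dimethoxyphenyl]ethan-1-one (racemic) | COc1cc(C(=O)C(Br)c2cc(OC)c(OC)c(OCc3ccccc3)c2)c(O)c(OCc2ccccc2)c1OC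
F8 | step 9 | 7-(benzyloxy)-2-[3-(benzyloxy)-4,5-dimethoxyphenyl]-5,6-dimethoxy-1-benzofuran-3(2H)-one (racemic) | COc1cc(C2Oc3c(OCc4ccccc4)c(OC)c(OC)cc3C2=O)cc(OCc2ccccc2)c1OC
F9 | step 3 | 2-(benzyloxy)-6-bromo-3,4-dimethoxyphenol | COc1cc(Br)c(O)c(OCc2ccccc2)c1OC
F10 | step 3 | 3-(benzyloxy)-1-bromo-2-{[3-(benzyloxy)-4,5-dimethoxyphenyl]methoxy}-4,5-dimethoxybenzene | COc1cc(Br)c(OCc2cc(OC)c(OC)c(OCc3ccccc3)c2)c(OCc2ccccc2)c1OC
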